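Everything rests on building ring B instead of coupling it. Ring B has the ether oxygen on C4', hydrogens on C2', C3' and C5', and the hydroxyl on C6' next to the chain on C1'. This pattern maps onto C6–C3 of a 4-aryloxy-2-pyranone plus the two carbons of a 1-siloxyalkyne. One [4+2] cycloaddition with loss of CO2 forms C1'–C2' and C5'–C6' and delivers the arene at the right oxidation level. The precursor pyranone already holds the coumarin C3–O–C4' link, set by addition–elimination on 4-bromo-2-pyranone. A methyl ester would not survive ynolate generation, so the alkyne carries its carboxyl group as a TIPS ester, exchanged for methyl during debenzylation.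

Key step: step 7

Assumption: 2,4-dihydroxy-5-methoxybenzaldehyde, N-acetylglycine, 4-hydroxy-2H-pyran-2-one and pent-4-ynoic acid are taken as purchasable; the target has no stereocentre, so none has to be set.

Step 1
Reactants: 1 2,4-dihydroxy-5-methoxybenzaldehyde
Product: 2 4-(benzyloxy)-2-hydroxy-5-methoxybenzaldehyde
Conditions: BnBr (1.05 equiv), CsHCO3, MeCN, 60 °C
Reagents that add atoms: benzyl bromide, BrCc1ccccc1
Why: Williamson ether synthesis under a weak base, in which the C4 hydroxyl para to the formyl group is the more acidic and accessible one, whereas the C2 hydroxyl is held in a hydrogen bond to the aldehyde and should stay free.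

Step 2
Reactants: 2 4-(benzyloxy)-2-hydroxy-5-methoxybenzaldehyde; 3 N-acetylglycine
Product: 5 N-[7-(benzyloxy)-6-methoxy-2-oxo-2H-chromen-3-yl]acetamide, via 2-methyl-1,3-oxazol-5(4H)-one 4 (not isolated)
Conditions: Ac2O, NaOAc, 110 °C
Reagents that add atoms: none
Why: Erlenmeyer–Plöchl azlactone condensation, in which 3 is dehydrated to azlactone 4, 4 condenses with the aldehyde, and the neighbouring phenol opens the azlactone carbonyl to close the lactone of the 3-acetamidocoumarin, a standard entry to this class.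

Step 3
Reactants: 5 N-[7-(benzyloxy)-6-methoxy-2-oxo-2H-chromen-3-yl]acetamide
Product: 7 7-(benzyloxy)-3-hydroxy-6-methoxy-2H-chromen-2-one, via 3-aminocoumarin 6 (not isolated)
Conditions: 3 M aq HCl, 1,4-dioxane, 95 °C, N2
Reagents that add atoms: water, O
Why: Acid hydrolysis of an enamide, in which the amide is cleaved to enamine 6 and its imine tautomer is hydrolysed to the 2,3-dione that rests as enol 7, while the aryl benzyl ether should hold because its cleavage needs concentrated or Lewis acid.

Step 4
Reactants: 8 4-hydroxy-2H-pyran-2-one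
Product: 9 4-bromo-2H-pyran-2-one
Conditions: Bu4NBr, P2O5, toluene, 100 °C
Reagents that add atoms: tetrabutylammonium bromide, CCCC[N+](CCCC)(CCCC)CCCC.[Br-]
Why: Deoxybromination of a vinylogous acid, in which P2O5 turns the C4 hydroxyl into a phosphate leaving group that bromide displaces by addition–elimination, as established for 4-hydroxy-6-methyl-2-pyranone and 4-hydroxycoumarin; the bromide is chosen over a sulfonate because an aryloxide cannot divert to attack at sulfur.

Step 5
Reactants: 7 7-(benzyloxy)-3-hydroxy-6-methoxy-2H-chromen-2-one; 9 4-bromo-2H-pyran-2-one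
Product: 10 4-{[7-(benzyloxy)-6-methoxy-2-oxo-2H-chromen-3-yl]oxy}-2H-pyran-2-one
Conditions: K2CO3, MeCN, 23→50 °C
Reagents that add atoms: none
Why: Addition–elimination (vinylogous acyl substitution) at C4 of the pyranone, the reaction type known for 4-bromo-2-pyranones and phenols, in which the weakly basic enolate oxygen of 7 adds to C4 and bromide leaves, so no metal-catalysed aryl–oxygen coupling is needed.

Step 6
Reactants: 11 pent-4-ynoic acid
Product: 14 triisopropylsilyl 5-[(triisopropylsilyl)oxy]pent-4-ynoate, via dilithio acetylide carboxylate 12 (not isolated), via dilithium ynolate carboxylate 13 (not isolated)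
Conditions: n-BuLi (2 equiv), THF, −78→0 °C; t-BuOOLi (from t-BuOOH + LiN(SiMe3)2), −78→0 °C; TIPSOTf (2.2 equiv), −78→0 °C
Reagents that add atoms: tert-butyl hydroperoxide, CC(C)(C)OO; triisopropylsilyl trifluoromethanesulfonate, CC(C)[Si](C(C)C)(C(C)C)OS(=O)(=O)C(F)(F)F; n-butyllithium, [Li]CCCC (lithium of 12 and 13 only)
Why: Oxidation of a lithium acetylide with lithium tert-butyl peroxide to the ynolate followed by O-silylation with a bulky silyl triflate, the standard route from terminal alkynes to TIPS siloxyalkynes, in which the carboxylate made by the first equivalent of n-BuLi shields the carboxyl carbon and its α-hydrogens from the bases and ends as the TIPS ester.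

Step 7
Reactants: 10 4-{[7-(benzyloxy)-6-methoxy-2-oxo-2H-chromen-3-yl]oxy}-2H-pyran-2-one; 14 triisopropylsilyl 5-[(triisopropylsilyl)oxy]pent-4-ynoate
Product: 16 triisopropylsilyl 3-(4-{[7-(benzyloxy)-6-methoxy-2-oxo-2H-chromen-3-yl]oxy}-2-[(triisopropylsilyl)oxy]phenyl)propanoate, via bicyclic lactone 15 (not isolated)
Conditions: 14 (2 equiv, slow addition), AgNTf2 (20 mol %), 4 Å MS, ClCH2CH2Cl, 60 °C
Reagents that add atoms: none
Why: Proposed new method: AgNTf2 polarises the two partners so that the chain-bearing, nucleophilic alkyne carbon of 14 adds to the electrophilic C6 of pyranone 10 and the silyl ketenium carbon thus formed is captured by C3 of the dienolate (one asynchronous event or two steps), which gives bridged lactone 15; 15 then expels CO2 by retro-[4+2] and ring B emerges aromatic as its silyl ether without any oxidation. The closest known reaction types are the Diels–Alder/decarboxylation of 2-pyranones with alkynes, ynamines and ketene acetals and the silver-salt-promoted formal inverse-demand [4+2] reactions of siloxyalkynes with 1,2-diazines and simple 2-pyranones, whereas a 2-pyranone whose only substituent is a 4-aryloxy donor is unproven. The one ring formed, carbocycle B, is closed by intermolecular [4+2] addition across C3 and C6 of the diene (bonds C5'–C6' and C1'–C2'). No stereocentre remains, since both bridgeheads of racemic 15 become sp2 carbons on loss of CO2. The step needs regioselectivity, and both polarisations secure it: C6 is the vinylogous acceptor terminus, the C4 oxygen enriches C3, and the silyloxy group makes the distal alkyne carbon the nucleophile, so C6' (oxygen) should end up meta and C1' (chain) para to C4'. It also needs chemoselectivity, which rests on the coumarin C3=C4 bond being trisubstituted, benzo-fused and donor-substituted and on the bulky TIPS ester being too hindered to trap the ketenium ion.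

Step 8
Reactants: 16 triisopropylsilyl 3-(4-{[7-(benzyloxy)-6-methoxy-2-oxo-2H-chromen-3-yl]oxy}-2-[(triisopropylsilyl)oxy]phenyl)propanoate
Product: 18 methyl 3-(4-{[7-hydroxy-6-methoxy-2-oxo-2H-chromen-3-yl]oxy}-2-[(triisopropylsilyl)oxy]phenyl)propanoate, via 7-hydroxy silyl ester 17 (not isolated)
Conditions: BCl3 (4 equiv), C6HMe5 (4 equiv), CH2Cl2, −78 °C; then MeOH, −78→40 °C
Reagents that add atoms: methanol, CO
Why: Debenzylation of an aryl benzyl ether with BCl3 and pentamethylbenzene as a non-basic cation scavenger, which at −78 °C should spare the coumarin, the C6 methyl ether and the aryl TIPS ether, followed by acid-catalysed methanolysis of the labile silyl ester in the HCl/B(OMe)3/MeOH mixture formed on quenching (Fischer-type esterification, the same medium used to make methyl esters of fatty acids).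

Step 9
Reactants: 18 methyl 3-(4-{[7-hydroxy-6-methoxy-2-oxo-2H-chromen-3-yl]oxy}-2-[(triisopropylsilyl)oxy]phenyl)propanoate
Product: 19 methyl 3-(2-hydroxy-4-{[7-hydroxy-6-methoxy-2-oxo-2H-chromen-3-yl]oxy}phenyl)propanoate (CNP0259806.0)
Conditions: Bu4NF, AcOH (1:1), THF, 0 °C
Reagents that add atoms: none
Why: Fluoride desilylation of an aryl silyl ether driven by the strong Si–F bond, with the acetic acid buffer keeping the C6' phenol protonated so that it should not close onto the methyl ester to a dihydrocoumarin.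

Compound list
1 | 2,4-dihydroxy-5-methoxybenzaldehyde | COc1cc(C=O)c(O)cc1O | starting material
2 | 4-(benzyloxy)-2-hydroxy-5-methoxybenzaldehyde | COc1cc(C=O)c(O)cc1OCc1ccccc1 | intermediate
3 | N-acetylglycine | CC(=O)NCC(=O)O | starting material
4 | 2-methyl-1,3-oxazol-5(4H)-one (not isolated) | CC1=NCC(=O)O1 | intermediate
5 | N-[7-(benzyloxy)-6-methoxy-2-oxo-2H-chromen-3-yl]acetamide | CC(=O)Nc1cc2cc(OC)c(OCc3ccccc3)cc2oc1=O | intermediate
6 | 3-amino-7-(benzyloxy)-6-methoxy-2H-chromen-2-one (not isolated) | Nc1cc2cc(OC)c(OCc3ccccc3)cc2oc1=O | intermediate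
7 | 7-(benzyloxy)-3-hydroxy-6-methoxy-2H-chromen-2-one | Oc1cc2cc(OC)c(OCc3ccccc3)cc2oc1=O | intermediate
8 | 4-hydroxy-2H-pyran-2-one | O=c1cc(O)cco1 | starting material
9 | 4-bromo-2H-pyran-2-one | O=c1cc(Br)cco1 | intermediate
10 | 4-{[7-(benzyloxy)-6-methoxy-2-oxo-2H-chromen-3-yl]oxy}-2H-pyran-2-one | O=c1cc(Oc2cc3cc(OC)c(OCc4ccccc4)cc3oc2=O)cco1 | intermediate
11 | pent-4-ynoic acid | C#CCCC(=O)O | starting material
12 | lithium 5-lithiopent-4-ynoate (not isolated) | [Li]C#CCCC(=O)O[Li] | intermediate
13 | dilithium 5-oxidopent-4-ynoate (not isolated) | [Li]OC#CCCC(=O)O[Li] | intermediate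
14 | triisopropylsilyl 5-[(triisopropylsilyl)oxy]pent-4-ynoate | CC(C)[Si](C(C)C)(C(C)C)OC#CCCC(=O)O[Si](C(C)C)(C(C)C)C(C)C | intermediate
15 | triisopropylsilyl 3-(8-{[7-(benzyloxy)-6-methoxy-2-oxo-2H-chromen-3-yl]oxy}-3-oxo-5-[(triisopropylsilyl)oxy]-2-oxabicyclo[2.2.2]octa-5,7-dien-6-yl)propanoate (racemic, one enantiomer drawn, not isolated) | O=C1O[C@@H]2C=C(Oc3cc4cc(OC)c(OCc5ccccc5)cc4oc3=O)[C@H]1C(O[Si](C(C)C)(C(C)C)C(C)C)=C2CCC(=O)O[Si](C(C)C)(C(C)C)C(C)C | intermediate
16 | triisopropylsilyl 3-(4-{[7-(benzyloxy)-6-methoxy-2-oxo-2H-chromen-3-yl]oxy}-2-[(triisopropylsilyl)oxy]phenyl)propanoate | CC(C)[Si](C(C)C)(C(C)C)OC(=O)CCc1ccc(Oc2cc3cc(OC)c(OCc4ccccc4)cc3oc2=O)cc1O[Si](C(C)C)(C(C)C)C(C)C | intermediate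
17 | triisopropylsilyl 3-(4-{[7-hydroxy-6-methoxy-2-oxo-2H-chromen-3-yl]oxy}-2-[(triisopropylsilyl)oxy]phenyl)propanoate (not isolated) | CC(C)[Si](C(C)C)(C(C)C)OC(=O)CCc1ccc(Oc2cc3cc(OC)c(O)cc3oc2=O)cc1O[Si](C(C)C)(C(C)C)C(C)C | intermediate
18 | methyl 3-(4-{[7-hydroxy-6-methoxy-2-oxo-2H-chromen-3-yl]oxy}-2-[(triisopropylsilyl)oxy]phenyl)propanoate | COC(=O)CCc1ccc(Oc2cc3cc(OC)c(O)cc3oc2=O)cc1O[Si](C(C)C)(C(C)C)C(C)C | intermediate
19 | methyl 3-(2-hydroxy-4-{[7-hydroxy-6-methoxy-2-oxo-2H-chromen-3-yl]oxy}phenyl)propanoate | COC(=O)CCc1ccc(Oc2cc3cc(OC)c(O)cc3oc2=O)cc1O | target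

Total step count: 9. Longest linear sequence: 7 steps (steps 1, 2, 3, 5, 7, 8, 9).

Steps most likely to fail

**Step 7.**
- What may go wrong: the donor-substituted diene may react too slowly. Silver-induced oligomerisation, hydration or oxygen-to-carbon silyl migration of the alkyne could then consume it first. The zwitterion could also close at C5 to a four-membered ring instead of at C3.
- Fallback: known chemistry, with ring B bought and not built. It sets out from 2 and comes back at 19.
- 7-Hydroxy-3,4-dihydro-2H-chromen-2-one F1 is purchased; its lactone ties up the C6' oxygen and the chain carboxyl. It is O-alkylated with tert-butyl bromoacetate (K2CO3, acetone) to tert-butyl [(2-oxo-3,4-dihydro-2H-chromen-7-yl)oxy]acetate F2.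
- CF3CO2H in CH2Cl2 frees [(2-oxo-3,4-dihydro-2H-chromen-7-yl)oxy]acetic acid F3.
- Perkin-type condensation of this acid with 2 (Ac2O, Et3N, 110 °C) is the standard way from salicylaldehydes and aryloxyacetic acids to 3-aryloxycoumarins. It should give 7-(benzyloxy)-6-methoxy-3-[(2-oxo-3,4-dihydro-2H-chromen-7-yl)oxy]-2H-chromen-2-one F4.
- BCl3/C6HMe5 at −78 °C, then MeOH at 40 °C, should remove the benzyl group and open the dihydrocoumarin lactone to the methyl ester and the C6' phenol, which is 19.

**Step 6.**
- What may go wrong: sluggish oxygen transfer to the sparingly soluble dianion, silylation of the ynolate at carbon instead of oxygen, or loss of the silyl ester during purification.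
- Fallback: the carboxyl group is locked as a base-inert bicyclic orthoester instead of a carboxylate. It sets out from 11 and comes back at 18.
- Esterification of 11 with 3-methyl-3-oxetanemethanol (EDC·HCl, DMAP, CH2Cl2) gives (3-methyloxetan-3-yl)methyl pent-4-ynoate F5.
- BF3·OEt2 (catalytic, CH2Cl2, −15 °C) rearranges it to 1-(but-3-yn-1-yl)-4-methyl-2,6,7-trioxabicyclo[2.2.2]octane F6.
- The same acetylide oxidation and silylation, now with one equivalent each of n-BuLi and TIPSOTf, gives triisopropyl{[4-(4-methyl-2,6,7-trioxabicyclo[2.2.2]octan-1-yl)but-1-yn-1-yl]oxy}silane F7.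
- Cycloaddition with 10 under the conditions of step 7 gives 7-(benzyloxy)-6-methoxy-3-{4-[2-(4-methyl-2,6,7-trioxabicyclo[2.2.2]octan-1-yl)ethyl]-3-[(triisopropylsilyl)oxy]phenoxy}-2H-chromen-2-one F8.
- The conditions of step 8 then debenzylate. The methanolic HCl should open the orthoester and transesterify it to the methyl ester 18.

**Step 5.**
- What may go wrong: attack of the ambident enolate of 7 through C4 instead of oxygen, or opening of the C6-unsubstituted pyranone by 1,6-addition of the nucleophile or base.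
- Fallback: the coumarin is closed around an ether oxygen that is already in place. It sets out from 8 (together with 2), comes back at 10, and makes steps 2 to 5 unnecessary.
- O-alkylation of 8 with tert-butyl bromoacetate (K2CO3, DMF) gives tert-butyl [(2-oxo-2H-pyran-4-yl)oxy]acetate F9.
- CF3CO2H in CH2Cl2 gives [(2-oxo-2H-pyran-4-yl)oxy]acetic acid F10.
- Perkin-type condensation of this acid with 2 (Ac2O, Et3N, 100 °C) should give 10.

Further compounds
F1 | step 7 | 7-hydroxy-3,4-dihydro-2H-chromen-2-one (purchased) | O=C1CCc2ccc(O)cc2O1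
F2 | step 7 | tert-butyl [(2-oxo-3,4-dihydro-2H-chromen-7-yl)oxy]acetate | CC(C)(C)OC(=O)COc1ccc2CCC(=O)Oc2c1
F3 | step 7 | [(2-oxo-3,4-dihydro-2H-chromen-7-yl)oxy]acetic acid | OC(=O)COc1ccc2CCC(=O)Oc2c1
F4 | step 7 | 7-(benzyloxy)-6-methoxy-3-[(2-oxo-3,4-dihydro-2H-chromen-7-yl)oxy]-2H-chromen-2-one | COc1cc2cc(Oc3ccc4CCC(=O)Oc4c3)c(=O)oc2cc1OCc1ccccc1
F5 | step 6 | (3-methyloxetan-3-yl)methyl pent-4-ynoate | C#CCCC(=O)OCC1(C)COC1
F6 | step 6 | 1-(but-3-yn-1-yl)-4-methyl-2,6,7-trioxabicyclo[2.2.2]octane | C#CCCC12OCC(C)(CO1)CO2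
F7 | step 6 | triisopropyl{[4-(4-methyl-2,6,7-trioxabicyclo[2.2.2]octan-1-yl)but-1-yn-1-yl]oxy}silane | CC(C)[Si](C(C)C)(C(C)C)OC#CCCC12OCC(C)(CO1)CO2
F8 | step 6 | 7-(benzyloxy)-6-methoxy-3-{4-[2-(4-methyl-2,6,7-trioxabicyclo[2.2.2]octan-1-yl)ethyl]-3-[(triisopropylsilyl)oxy]phenoxy}-2H-chromen-2-one | CC(C)[Si](C(C)C)(C(C)C)Oc1cc(Oc2cc3cc(OC)c(OCc4ccccc4)cc3oc2=O)ccc1CCC12OCC(C)(CO1)CO2
F9 | step 5 | tert-butyl [(2-oxo-2H-pyran-4-yl)oxy]acetate | CC(C)(C)OC(=O)COc1ccoc(=O)c1
F10 | step 5 | [(2-oxo-2H-pyran-4-yl)oxy]acetic acid | OC(=O)COc1ccoc(=O)c1
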